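Nobody has the constants of these steps, yet one combination of them can be read from the two earlier runs. The question is how the ratio of side product to target moves in the new flask.

| flask | starting material | reagent | protic impurity | remark | time |
|---|---|---|---|---|---|
| gamma | 1 M | 2.5 equiv | 0.10 M | run made earlier |  |
| beta | 1 M | 2.5 equiv | 0.40 M | run made earlier |  |
| flask | 1.0 M | 2.50 equiv | 0.200 M |  | 2.0 h |

| run | time / min | side product / % | target / % | starting material / % |
|---|---|---|---|---|
| gamma | 8.00 | 5.1 | 7.5 | 42.8 |
| gamma | 12.0 | 6.9 | 14.2 | 32.2 |
| gamma | 20.0 | 6.2 | 24.7 | 20.4 |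
| gamma | 25.0 | 8.7 | 32.4 | 15.6 |
| gamma | 40.0 | 9.3 | 46.1 | 7.6 |
| gamma | 60.0 | 11.4 | 62.5 | 3.6 |
| gamma | 90.0 | 11.8 | 73.7 | 0.4 |
| beta | 15.0 | 5.2 | 14.1 | 13.3 |
| beta | 30.0 | 8.0 | 28.7 | 2.6 |
| beta | 40.0 | 7.2 | 34.4 | 2.7 |
| beta | 60.0 | 5.7 | 44.9 | 0.8 |
| beta | 80.0 | 7.0 | 47.9 | 0.4 |
| beta | 90.0 | 6.3 | 50.2 | 0 |

(scatter of a reading: 1 percentage point)

- ratio of side product to target at 2.0 min
- ratio of side product to target at 15 min
- ratio of side product to target at 2.0 h



The first chemist divides the rate at which side product forms by the rate at which target forms, so that time drops out. She supposes that both leave one precursor, with reagent pressing towards target. The ratio is then a fixed concentration over the reagent level, and she calls that concentration the branch level, a selectivity factor that carries a concentration.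

If each surviving starting material costs two of reagent, the mean reagent level is the charge minus the survivors, counted as side product plus target. The last readings give 0.263 M in gamma and 0.243 M in beta, so she takes the mean, 0.253 M.

The shortfall at the last reading is 14.1 % in gamma and 43.5 % in beta, which is 0.980 of starting material per added impurity. She therefore counts 0.800 M of survivors in the new flask, a mean reagent level of 1.70 M, and a ratio of 0.149 at 2.0 h. With reagent still at its charge, early on, her ratio is 0.101.

The second chemist points to the lag instead: gamma reads 0.680 at 8.00 min and 0.269 at 25.0 min, so the ratio starts high and falls as target arrives.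

The forecast takes the second chemist's side, with 1.5, 0.37 and 0.14 at the three times, holding that “target is still in its lag” at the earliest.

The flask gives 1.67, 0.386 and 0.148.

    starting material + reagent → intermediate A (k = 0.0472 M⁻¹ min⁻¹)
    reagent + intermediate A → intermediate B (k = 0.891 M⁻¹ min⁻¹)
    intermediate A → side product (k = 0.210 min⁻¹)
    intermediate B ⇌ intermediate C (K = 1.70, k = 0.992 min⁻¹)
    intermediate B → target (k = 0.105 min⁻¹)
    starting material + protic impurity → quenched substrate (k = 1.24 M⁻¹ min⁻¹)

The second chemist wins early: in the flask, 1.67 at 2.0 min stands far above the first chemist's 0.101. Part of that early height is due to the loss of intermediate B to intermediate C, both ways: the simulated run without that step gives 1.12 at 2.0 min. The first keeps the late flask, where a reading ten times later changes the ratio little, and her 0.149 stands beside 0.148. In the neighbour flask with 1.00 equiv of reagent, the branch level over charge minus survivors gives 0.584, and that flask stands at 0.641.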